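(All runs stem from a simulated flask for an exercise, noise included.)

- I started from the small charge of the south-west run: it holds less starting material, 0.0500 M, than partner, 0.0830 M, so starting material is the limiting reagent.

| flask | starting material | partner | target | time |
|---|---|---|---|---|
| south | 0.100 M | 0.250 M |  |  |
| south-east | 0.0600 M | 0.210 M |  |  |
| north-west | 0.100 M | 0.120 M |  |  |
| east | 0.100 M | 0.250 M | 0.0500 M |  |
| south-west | 0.0500 M | 0.0830 M |  | 36 min |

| south run: time / min | south run: [target] / M | south-east run: time / min | south-east run: [target] / M | north-west run: time / min | north-west run: [target] / M | east run: time / min | east run: [target] / M |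
|---|---|---|---|---|---|---|---|
| 1.6 | 0.0041 | 1.6 | 0.0015 | 1.6 | 0.0017 | 1.6 | 0.0572 |
| 4.9 | 0.0141 | 4.9 | 0.0061 | 4.9 | 0.0057 | 4.9 | 0.0726 |
| 9.3 | 0.0250 | 9.3 | 0.0123 | 9.3 | 0.0125 | 9.3 | 0.0878 |
| 15 | 0.0383 | 15 | 0.0185 | 15 | 0.0175 | 15 | 0.0997 |
| 21 | 0.0487 | 21 | 0.0226 | 21 | 0.0229 | 21 | 0.1065 |
| 28 | 0.0580 | 28 | 0.0280 | 28 | 0.0296 | 28 | 0.1067 |
| 36 | 0.0624 | 36 | 0.0323 | 36 | 0.0340 | 36 | 0.1038 |

(standard deviation of a reading: 8 × 10⁻⁴ M)

- Overall: starting material + partner -> target.
- Constant volume, constant temperature.
- An order is taken over about fifteen percent of the charge, up and down.

- the exponent of [partner] in the starting rate at the charge of the south run (at the point where two percent of the starting material have become target)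
- the exponent of [starting material] in the starting rate at the charge of the south run (at the point where two percent of the starting material have become target) (one fixed amount of target, the same in the runs compared)
- target in the south-west run at 36 min, as a share of the starting material charged

- I reckoned with two amounts: the target the south-west run makes by 36 min, and a crossover level read from the east run.
- By 9.3 min the south run had made 0.0250 M and the north-west run 0.0125 M, which gave me a partner order of 0.944. The south-east run, with 0.0123 M at that time, gave a starting-material order of 1.05.
- I therefore took both orders as first and read a plain rate constant of 0.108 M⁻¹ min⁻¹ from the south run.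
- The east run, charged with 0.0500 M of target and the same starting material and partner as the south run, had gained 1.51 times the south amount by 9.3 min. I took the extra rate as proportional to [target] and named the crossover level, the [target] at which the target-carried path equals the plain path at equal [starting material] and [partner]: 0.0977 M, a reading.
- For the south-west run I held [partner] at its charge, which gave a filling time of 112 min, a share of 27.5% and 0.0137 M of target. That is 0.140 of the crossover level, so I expected the plain path to carry the south-west run.
- The forecast gave orders of 1.05 and 1.05 and a share of 24.5%, less than mine, on the ground that “Late rates in the other runs fit reversibility”.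
- The south-west run gave 23.7%, with a partner order of 1.0 and a starting-material order of 1.0, under this scheme:

    starting material ⇌ intermediate, settled at all times (0.1850)
    intermediate + partner → target (0.6960 M⁻¹ min⁻¹)
    target → decomposed product (0.01080 min⁻¹)
    starting material + partner + target → 2 target (3.048 M⁻² min⁻¹)

- Across the runs, the conversion of starting material + partner + target into 2 target moves the readings by 17 times the scatter (root mean square). The south-west target of 0.0118 M stands at 0.121 of the crossover level, while the last south reading, 0.0624 M at 36 min, stands at 0.639 of it.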